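Assumption: the target, 3-henicosyl-2-hydroxy-5-methoxy-1,4-benzoquinone (C28H48O4, unbranched C21 chain), has no stereocentre and no stereogenic double bond, so it is achiral and no stereocontrol is needed.

**Retrosynthetic overview**
- Target ⇒ cleave the C5–OCH3 bond: site-selective mono-O-methylation of 3-henicosyl-2,5-dihydroxy-1,4-benzoquinone at the vinylogous acid not flanked by the chain.
- ⇒ cleave the ring–chain C–C bond at the quinone oxidation level: a single decarboxylative radical C–H alkylation of C2h-symmetric 2,5-dihydroxy-1,4-benzoquinone with the C21 radical from docosanoic (behenic, C22) acid. This desymmetrisation is the key step.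
- ⇒ 2,5-dihydroxy-1,4-benzoquinone from hydroquinone by oxidative dearomatisation with double hydroxylation.
- No ring is formed; the only ring is carried over from hydroquinone.

**Route**

Step 1
Reactants: 1 hydroquinone (benzene-1,4-diol)
Product: 4 2,5-dihydroxy-1,4-benzoquinone, via 1,4-benzoquinone 2 (not isolated), via disodium salt 3 (not isolated)
Conditions: 30% aq H2O2 (3.3 equiv), 50% aq NaOH, 45–50 °C; then conc. HCl to pH 1, 0 °C, filter
Reagents that add atoms: hydrogen peroxide, OO; sodium hydroxide, [Na+].[OH-] (its sodium stays only in intermediate 3)
Why: Oxidative dearomatisation: alkaline H2O2 oxidises the hydroquinone dianion to quinone 2, two Weitz–Scheffer-type nucleophilic hydroxylation/re-oxidation cycles install oxygen at C2 and C5, and the sparingly soluble disodium salt 3 precipitates and is thereby protected from over-oxidation until HCl liberates 4.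

Step 2
Reactants: 4 2,5-dihydroxy-1,4-benzoquinone (3 equiv); 5 docosanoic acid (behenic acid, 1 equiv, limiting)
Product: 7 3-henicosyl-2,5-dihydroxy-1,4-benzoquinone, via henicosyl radical 6 (not isolated)
Conditions: AgNO3 (0.3 equiv), (NH4)2S2O8 (1.5 equiv, added slowly), MeCN/0.1 M aq H2SO4 (2:1), 80 °C; filter, wash with water, recrystallise (dioxane)
Reagents that add atoms: none
Why: Jacobsen–Torssell (Minisci-type) Ag(I)/persulfate decarboxylative radical C–H alkylation: Ag(II) oxidises the carboxylate of 5, loss of CO2 gives the primary C21 radical 6, which adds to one of the two equivalent C–H carbons of symmetric 4 (the adduct radical is captodatively stabilised and re-oxidised to the quinone), so the first alkylation can give only one constitutional isomer and the excess of 4 suppresses the second; hydroxyquinones are established acceptors in this reaction type and 4 is known to take alkyl radicals from diacyl peroxides; no stereocentre is formed.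

Step 3
Reactants: 7 3-henicosyl-2,5-dihydroxy-1,4-benzoquinone
Product: 8 3-henicosyl-2-hydroxy-5-methoxy-1,4-benzoquinone
Conditions: MeOH/CHCl3 (4:1), conc. H2SO4 (0.2 equiv), 55 °C, stopped when 7 is consumed; cool, crystallise
Reagents that add atoms: methanol, CO
Why: Acid-catalysed vinylogous Fischer esterification (addition–elimination of MeOH): the vinylogous acid around ring C6–H is unhindered, whereas the one flanking the C21 chain is shielded and its methyl ether would be twisted out of conjugation and readily re-hydrolysed by the water formed, so the 5-O-methyl ether is the favoured mono-ether; no stereocentre is formed.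

**Compound list**
1 | hydroquinone (benzene-1,4-diol) | Oc1ccc(O)cc1 | starting material
2 | 1,4-benzoquinone | O=C1C=CC(=O)C=C1 | intermediate
3 | disodium 2,5-dioxido-1,4-benzoquinone (disodium salt of 4) | [Na+].[Na+].[O-]C1=CC(=O)C([O-])=CC1=O | intermediate
4 | 2,5-dihydroxy-1,4-benzoquinone | OC1=CC(=O)C(O)=CC1=O | intermediate
5 | docosanoic acid (behenic acid) | CCCCCCCCCCCCCCCCCCCCCC(=O)O | starting material
6 | henicosyl radical (henicosan-1-yl) | CCCCCCCCCCCCCCCCCCCC[CH2] | intermediate
7 | 3-henicosyl-2,5-dihydroxy-1,4-benzoquinone | CCCCCCCCCCCCCCCCCCCCCC1=C(O)C(=O)C=C(O)C1=O | intermediate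
8 | 3-henicosyl-2-hydroxy-5-methoxy-1,4-benzoquinone | CCCCCCCCCCCCCCCCCCCCCC1=C(O)C(=O)C=C(OC)C1=O | target

**Step count**
Total steps: 3. Longest linear sequence: 3 (1 → 4 → 7 → 8; acid 5 enters at step 2 as purchased).

**Steps most likely to fail, with fallbacks**

Step 2 (highest risk: modest radical-trapping efficiency of the free dihydroxyquinone, oxidative degradation of 4, some 3,6-dialkylation, poor solubility of the C22 acid). The fallback sets out from 4 and returns at 7 by a polar, two-electron reductive alkylation instead of a radical one. Commercial henicosan-1-ol is oxidised with PhI(OAc)2 and catalytic TEMPO in CH2Cl2 to henicosanal F1. F1 (1 equiv) is stirred with 4, Hantzsch ester (1.1 equiv) and catalytic L-proline in CH2Cl2 at room temperature. Proline-mediated Knoevenagel condensation at the ring C–H of 4 gives the quinone-methide-type adduct 5-hydroxy-3-henicosylidenecyclohex-5-ene-1,2,4-trione F2, which is not isolated. Conjugate hydride transfer from the Hantzsch ester to F2 then delivers 7.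

Step 3 (risk: over-methylation to the diether, or an inseparable mixture of mono-ethers). The fallback sets out from 7 and returns at 8 by exhaustive protection followed by selective deprotection. Both hydroxyls are methylated with dimethyl sulfate and K2CO3 in refluxing acetone to give 3-henicosyl-2,5-dimethoxy-1,4-benzoquinone F3. F3 is then treated with 70% HClO4 in THF at room temperature. This hydrolyses only the sterically twisted methoxy group next to the alkyl chain (the known behaviour of 3-alkyl-2,5-dimethoxyquinones) and leaves the 5-methoxy group in place, giving 8.

Step 1 (lowest risk: over-oxidation or humic by-products if the temperature or peroxide dosing drifts). The fallback sets out from 1 and returns at 4 by alkoxylation and hydrolysis instead of direct peroxide hydroxylation. Hydroquinone is oxidised with NaClO3 and catalytic V2O5 in 2% aq H2SO4 to 1,4-benzoquinone 2, which is isolated this time. Quinone 2 (3 equiv) is refluxed in MeOH with ZnCl2; two conjugate additions of methanol, each re-oxidised by excess 2, give 2,5-dimethoxy-1,4-benzoquinone F4, which crystallises out. The two vinylogous esters of F4 are saponified with 2 M aq NaOH at 60 °C and the solution is acidified with HCl to give 4.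

**Further compounds**
F1 | step 2 | henicosanal | CCCCCCCCCCCCCCCCCCCCC=O
F2 | step 2 | 5-hydroxy-3-henicosylidenecyclohex-5-ene-1,2,4-trione | CCCCCCCCCCCCCCCCCCCCC=C1C(=O)C(=O)C=C(O)C1=O
F3 | step 3 | 3-henicosyl-2,5-dimethoxy-1,4-benzoquinone | CCCCCCCCCCCCCCCCCCCCCC1=C(OC)C(=O)C=C(OC)C1=O
F4 | step 1 | 2,5-dimethoxy-1,4-benzoquinone | COC1=CC(=O)C(OC)=CC1=O
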